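**Plan**

1. Atom labels (target lactone numbering, kept for all intermediates): O1, C2 (C=O), C3 (quaternary carbinol), C4, C5 (OCH2); C7' is the benzylic carbinol carbon on C4.
2. Retrosynthetic cuts, in order: the two phenol O–benzyl groups; the lactone bond O1–C2 (back to a methyl ester and a C5 hydroxyl); C5–OH back to C5–Si, so that C5, Si and the C7' oxygen sit in a 1-oxa-2-silacyclopentane; C4–C5 and C3–OH together (radical ring closure with O2 capture); C3–CH2Ar (Negishi); C7'–alkyne (asymmetric alkynylation).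
3. Enabling feature: O1–C5–C4–C7'–OH is a 2-substituted propane-1,3-diol, so the benzylic oxygen can carry a silicon tether that delivers C5 to C4. C3 lies α to the C2 carbonyl, so a C3=C4 enoate accepts the tethered radical at C4 and passes the spin to C3 for C–O bond formation.
4. Forward: O-benzylvanillin + methyl propiolate → ynoate → (Z)-α-iodo enoate → (E)-α-benzyl enoate → silyl tether → oxasilolane ring (C4–C5 bond, C3–OH) → Tamao oxidation, after which the lactone ring (O1–C2) closes → debenzylation.
5. Stereochemistry: C7' from the Me2Zn/ProPhenol catalyst; C4 from C7' (allylic strain in the 5-exo transition state, trans-oxasilolane); C3 from C4 (facial control in O2 capture of the acyclic radical).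

Key step: step 6

Assumption: the (R,R)-ProPhenol/Me2Zn catalyst is taken to deliver the alkynyl group to the Re face of the aryl aldehyde; if the sense is the opposite, the (S,S)-ligand is used and nothing else changes.

**Route**

Step 1
Reactants: 1 4-(benzyloxy)-3-methoxybenzaldehyde; 2 methyl propiolate
Product: 3 methyl (S)-4-[4-(benzyloxy)-3-methoxyphenyl]-4-hydroxybut-2-ynoate
Conditions: Me2Zn (3 equiv), (R,R)-ProPhenol (20 mol%), Ph3P=O (40 mol%), PhMe, 0 °C; aq. NH4Cl
Reagents that add atoms: none
Why: Me2Zn/ProPhenol-catalysed asymmetric alkynylation of an aryl aldehyde, in which the dinuclear zinc alkynyl complex adds the propiolate to the Re face and so sets C7' (S in 3 because the alkynyl group outranks the aryl group; the same spatial arrangement is R from 4 onward).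

Step 2
Reactants: 3 methyl (S)-4-[4-(benzyloxy)-3-methoxyphenyl]-4-hydroxybut-2-ynoate
Product: 5 methyl (R,Z)-4-[4-(benzyloxy)-3-methoxyphenyl]-4-hydroxy-2-iodobut-2-enoate, via sodium alkenylaluminate chelate 4 (not isolated)
Conditions: NaAlH2(OCH2CH2OMe)2, THF, −72 °C; then I2, −72 → −20 °C; aq. Na2S2O3/Rochelle salt
Reagents that add atoms: iodine, II
Why: Alkoxide-directed trans-hydroalumination of the γ-hydroxy ynoate puts hydride on C4 and aluminium on C3 inside a five-membered chelate, and iodinolysis of the C–Al bond with retention gives the iodide with the ester trans to C7', a geometry that cannot lactonise onto the C7' hydroxyl.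

Step 3
Reactants: 6 [4-(benzyloxy)-3-methoxyphenyl]methanol
Product: 7 1-(benzyloxy)-4-(chloromethyl)-2-methoxybenzene
Conditions: SOCl2, CH2Cl2, 0 °C → rt
Reagents that add atoms: thionyl chloride, O=S(Cl)Cl
Why: Deoxychlorination of a benzylic alcohol by SOCl2 through the chlorosulfite.

Step 4
Reactants: 7 1-(benzyloxy)-4-(chloromethyl)-2-methoxybenzene; 5 methyl (R,Z)-4-[4-(benzyloxy)-3-methoxyphenyl]-4-hydroxy-2-iodobut-2-enoate
Product: 9 methyl (R,E)-2-[4-(benzyloxy)-3-methoxybenzyl]-4-[4-(benzyloxy)-3-methoxyphenyl]-4-hydroxybut-2-enoate, via benzylic zinc chloride 8 (not isolated)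
Conditions: 7, Zn dust, LiCl, THF, rt; then 5 (8 in excess, slow addition), Pd(OAc)2 (2 mol%), SPhos (4 mol%), THF, rt
Reagents that add atoms: none
Why: LiCl-promoted zinc insertion into the benzylic chloride followed by Negishi coupling with the α-iodo enoate, whose oxidative addition and reductive elimination retain the alkene geometry, so the new benzyl group ends cis to C7' and the ester stays trans to it.

Step 5
Reactants: 9 methyl (R,E)-2-[4-(benzyloxy)-3-methoxybenzyl]-4-[4-(benzyloxy)-3-methoxyphenyl]-4-hydroxybut-2-enoate; 10 (bromomethyl)chlorodimethylsilane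
Product: 11 methyl (R,E)-2-[4-(benzyloxy)-3-methoxybenzyl]-4-[4-(benzyloxy)-3-methoxyphenyl]-4-{[(bromomethyl)dimethylsilyl]oxy}but-2-enoate
Conditions: Et3N, DMAP (cat.), CH2Cl2, 0 °C; filtered through a short silica pad and used at once
Reagents that add atoms: none
Why: O-Silylation of the secondary allylic alcohol by the chlorosilane under amine base installs the radical precursor and the tether without touching C7'.

Step 6
Reactants: 11 methyl (R,E)-2-[4-(benzyloxy)-3-methoxybenzyl]-4-[4-(benzyloxy)-3-methoxyphenyl]-4-{[(bromomethyl)dimethylsilyl]oxy}but-2-enoate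
Product: 13 methyl (S)-3-[4-(benzyloxy)-3-methoxyphenyl]-2-{(4R,5R)-5-[4-(benzyloxy)-3-methoxyphenyl]-2,2-dimethyl-1,2-oxasilolan-4-yl}-2-hydroxypropanoate, via tertiary hydroperoxide 12 (not isolated)
Conditions: Bu3SnH (2.2 equiv, slow addition), dry air (slow stream), Et3B (0.2 equiv), PhMe (0.01 M), 0 °C; then PPh3, rt
Reagents that add atoms: dioxygen, O=O
Why: Proposed new method: Bu3Sn• abstracts bromine from 11 and the nucleophilic silylmethyl radical adds 5-exo-trig to C4, the electron-poor β-carbon of the enoate, which closes the 1-oxa-2-silacyclopentane and forms C4–C5; the tertiary α-ester radical at C3 then combines with O2 and the peroxyl radical takes hydrogen from Bu3SnH to give hydroperoxide 12, which PPh3 reduces in a polar step. The closest known reaction types are the hydrogen-terminated cyclization of (bromomethyl)dimethylsilyl ethers of allylic alcohols (Nishiyama–Stork) and the Bu3SnH/O2 oxygenative cyclization of halo acetals; their merger on a trisubstituted enoate to give a tertiary α-hydroxy ester is not known. The ring closes in the 5-exo-trig mode because 6-endo attack would have to take place at the fully substituted C3 and would give a non-stabilized radical. C4 is controlled by C7': allylic 1,3-strain with the cis benzyl group on C3 holds the C7'–H bond in the enoate plane, so the tether delivers C5 to the face that carries the oxygen and the aryl group ends up trans to the C3 side chain on the new ring, which is the (R) configuration at C4. C3 is controlled by C4: in the planar α-ester radical the C4–H bond should eclipse the ester group and O2 should enter anti to the more branched ring carbon C7', which gives (S), and this is the least secure element of the step. The step needs ring closure to outrun oxygen capture of the primary radical and oxygen capture to outrun hydrogen transfer at C3; the fast polarity-matched 5-exo addition, a slow air stream and slow addition of Bu3SnH at high dilution should secure both.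

Step 7
Reactants: 13 methyl (S)-3-[4-(benzyloxy)-3-methoxyphenyl]-2-{(4R,5R)-5-[4-(benzyloxy)-3-methoxyphenyl]-2,2-dimethyl-1,2-oxasilolan-4-yl}-2-hydroxypropanoate
Product: 15 (3S,4R)-3-[4-(benzyloxy)-3-methoxybenzyl]-4-{(R)-[4-(benzyloxy)-3-methoxyphenyl](hydroxy)methyl}-3-hydroxyoxolan-2-one, via triol methyl ester 14 (not isolated)
Conditions: KF, KHCO3, 30% aq. H2O2, THF/MeOH (1:1), rt → 40 °C; aq. Na2S2O3
Reagents that add atoms: hydrogen peroxide, OO
Why: Tamao–Fleming oxidation of the alkoxy(dialkyl)silane converts C5–Si into C5–OH and frees the C7' hydroxyl, after which the primary alkoxide transesterifies the methyl ester in a 5-exo-trig lactonisation, closure through the C7' oxygen being slower and leading to a more strained cis-aryl/hydroxymethyl lactone; no stereocenter is touched.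

Step 8
Reactants: 15 (3S,4R)-3-[4-(benzyloxy)-3-methoxybenzyl]-4-{(R)-[4-(benzyloxy)-3-methoxyphenyl](hydroxy)methyl}-3-hydroxyoxolan-2-one
Product: 16 (3S,4R)-3-hydroxy-4-[(R)-hydroxy(4-hydroxy-3-methoxyphenyl)methyl]-3-(4-hydroxy-3-methoxybenzyl)oxolan-2-one (CNP0352022.1)
Conditions: H2 (1 atm), Pd/C (10%), EtOAc, rt, stopped at complete conversion
Reagents that add atoms: none
Why: Hydrogenolysis of the two aryl benzyl ethers over Pd/C, which under neutral conditions is much faster than reduction of the benzylic C7'–OH bond and leaves the lactone and the tertiary alcohol alone.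

**Compound list**

1 | 4-(benzyloxy)-3-methoxybenzaldehyde | COc1cc(C=O)ccc1OCc1ccccc1 | starting material
2 | methyl propiolate | C#CC(=O)OC | starting material
3 | methyl (S)-4-[4-(benzyloxy)-3-methoxyphenyl]-4-hydroxybut-2-ynoate | COC(=O)C#C[C@@H](O)c1ccc(OCc2ccccc2)c(OC)c1 | intermediate
4 | sodium alkenylaluminate chelate: five-membered ring O–Al–C3=C4–C7' with (R)-C7', two 2-methoxyethoxy groups on Al, CO2Me on C3 | COC(=O)C1=C[C@H](c2ccc(OCc3ccccc3)c(OC)c2)O[Al-]1(OCCOC)OCCOC.[Na+] | intermediate (not isolated)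
5 | methyl (R,Z)-4-[4-(benzyloxy)-3-methoxyphenyl]-4-hydroxy-2-iodobut-2-enoate | COC(=O)/C(I)=C/[C@@H](O)c1ccc(OCc2ccccc2)c(OC)c1 | intermediate
6 | [4-(benzyloxy)-3-methoxyphenyl]methanol | COc1cc(CO)ccc1OCc1ccccc1 | starting material
7 | 1-(benzyloxy)-4-(chloromethyl)-2-methoxybenzene | COc1cc(CCl)ccc1OCc1ccccc1 | intermediate
8 | [4-(benzyloxy)-3-methoxybenzyl]zinc chloride | COc1cc(C[Zn]Cl)ccc1OCc1ccccc1 | intermediate (not isolated)
9 | methyl (R,E)-2-[4-(benzyloxy)-3-methoxybenzyl]-4-[4-(benzyloxy)-3-methoxyphenyl]-4-hydroxybut-2-enoate | COC(=O)/C(Cc1ccc(OCc2ccccc2)c(OC)c1)=C/[C@@H](O)c1ccc(OCc2ccccc2)c(OC)c1 | intermediate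
10 | (bromomethyl)chlorodimethylsilane | C[Si](C)(Cl)CBr | starting material
11 | methyl (R,E)-2-[4-(benzyloxy)-3-methoxybenzyl]-4-[4-(benzyloxy)-3-methoxyphenyl]-4-{[(bromomethyl)dimethylsilyl]oxy}but-2-enoate | COC(=O)/C(Cc1ccc(OCc2ccccc2)c(OC)c1)=C/[C@@H](O[Si](C)(C)CBr)c1ccc(OCc2ccccc2)c(OC)c1 | intermediate
12 | methyl (S)-3-[4-(benzyloxy)-3-methoxyphenyl]-2-{(4R,5R)-5-[4-(benzyloxy)-3-methoxyphenyl]-2,2-dimethyl-1,2-oxasilolan-4-yl}-2-hydroperoxypropanoate | COC(=O)[C@](OO)(Cc1ccc(OCc2ccccc2)c(OC)c1)[C@@H]1C[Si](C)(C)O[C@H]1c3ccc(OCc4ccccc4)c(OC)c3 | intermediate (not isolated)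
13 | methyl (S)-3-[4-(benzyloxy)-3-methoxyphenyl]-2-{(4R,5R)-5-[4-(benzyloxy)-3-methoxyphenyl]-2,2-dimethyl-1,2-oxasilolan-4-yl}-2-hydroxypropanoate | COC(=O)[C@](O)(Cc1ccc(OCc2ccccc2)c(OC)c1)[C@@H]1C[Si](C)(C)O[C@H]1c3ccc(OCc4ccccc4)c(OC)c3 | intermediate
14 | methyl (2S,3R,4R)-2-[4-(benzyloxy)-3-methoxybenzyl]-4-[4-(benzyloxy)-3-methoxyphenyl]-2,4-dihydroxy-3-(hydroxymethyl)butanoate | COC(=O)[C@](O)(Cc1ccc(OCc2ccccc2)c(OC)c1)[C@H](CO)[C@@H](O)c1ccc(OCc2ccccc2)c(OC)c1 | intermediate (not isolated)
15 | (3S,4R)-3-[4-(benzyloxy)-3-methoxybenzyl]-4-{(R)-[4-(benzyloxy)-3-methoxyphenyl](hydroxy)methyl}-3-hydroxyoxolan-2-one | COc1cc(C[C@@]2(O)C(=O)OC[C@@H]2[C@@H](O)c2ccc(OCc3ccccc3)c(OC)c2)ccc1OCc1ccccc1 | intermediate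
16 | (3S,4R)-3-hydroxy-4-[(R)-hydroxy(4-hydroxy-3-methoxyphenyl)methyl]-3-(4-hydroxy-3-methoxybenzyl)oxolan-2-one | COc1cc(C[C@@]2(O)C(=O)OC[C@@H]2[C@@H](O)c2ccc(O)c(OC)c2)ccc1O | target

**Step count**

Total steps: 8. Longest linear sequence: 7 (steps 1, 2, 4, 5, 6, 7, 8); step 3 is a one-step branch.

**Steps most likely to fail**

1. Step 6 (proposed new method). What may go wrong: oxygen capture of the primary silylmethyl radical before ring closure; hydrogen transfer to the C3 radical before oxygen capture; poor facial selectivity in the C–O bond formation at C3; or β-scission of an alkoxyl radical formed when stannyl radicals attack the hydroperoxide. Fallback, known chemistry, from 3 back to 15: the benzyl group is left out until the end and C3 is built by enolate chemistry, in which the benzyl electrophile enters anti to the C4 substituent (direct hydroxylation of an α-benzyl lactone enolate would put the hydroxyl on the wrong face). Trans-selective reduction of 3 (NaAlH2(OCH2CH2OMe)2, THF, −72 °C, proton quench) should give methyl (R,E)-4-[4-(benzyloxy)-3-methoxyphenyl]-4-hydroxybut-2-enoate F1. Silylation with 10 (Et3N, DMAP) should give methyl (R,E)-4-[4-(benzyloxy)-3-methoxyphenyl]-4-{[(bromomethyl)dimethylsilyl]oxy}but-2-enoate F2. The hydrogen-terminated silicon-tethered cyclization (Bu3SnH, AIBN, PhH, 80 °C) should give methyl 2-{(4S,5R)-5-[4-(benzyloxy)-3-methoxyphenyl]-2,2-dimethyl-1,2-oxasilolan-4-yl}acetate F3; the ring closure is again trans, but without a cis substituent on C3 a lower selectivity must be expected. Tamao oxidation with lactonisation (KF, KHCO3, H2O2) should give (R)-4-{(R)-[4-(benzyloxy)-3-methoxyphenyl](hydroxy)methyl}oxolan-2-one F4, and tert-butyldimethylsilyl triflate/2,6-lutidine its silyl ether (R)-4-{(R)-[4-(benzyloxy)-3-methoxyphenyl][(tert-butyldimethylsilyl)oxy]methyl}oxolan-2-one F5. Enolate hydroxylation (KN(SiMe3)2, then 2-(phenylsulfonyl)-3-phenyloxaziridine, THF, −78 °C) should give (3RS,4S)-4-{(R)-[4-(benzyloxy)-3-methoxyphenyl][(tert-butyldimethylsilyl)oxy]methyl}-3-hydroxyoxolan-2-one F6, both C3 epimers being usable. Its dianion (LiN(iPr)2, 2.2 equiv, THF/DMPU, −78 °C) is benzylated with 7 (NaI) to give (3S,4R)-3-[4-(benzyloxy)-3-methoxybenzyl]-4-{(R)-[4-(benzyloxy)-3-methoxyphenyl][(tert-butyldimethylsilyl)oxy]methyl}-3-hydroxyoxolan-2-one F7. Bu4NF/AcOH then removes the silyl group and returns 15.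

2. Step 7. What may go wrong: the ring may close through the C7' oxygen, or not close at all under the buffered peroxide conditions, and peroxide may cleave the α-hydroxy ester oxidatively. Fallback, from 13 back to 15: kinetic transesterification is replaced by thermodynamic relactonisation of the free acid. After the Tamao oxidation the crude 14 is saponified (LiOH, THF/H2O) to (2S,3R,4R)-2-[4-(benzyloxy)-3-methoxybenzyl]-4-[4-(benzyloxy)-3-methoxyphenyl]-2,4-dihydroxy-3-(hydroxymethyl)butanoic acid F8. Careful acidification to pH 3–4 at rt should close the lactone on the primary C5 hydroxyl, which gives the less strained ring, and return 15.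

3. Step 4. What may go wrong: protonolysis of the benzylic zinc reagent by the free hydroxyl, homocoupling of the benzylic zinc reagent, or loss of alkene geometry at palladium followed by lactonisation to a butenolide. Fallback, from 3 and 7 back to 9: the polarity of the coupling is reversed. The alkenylaluminate 4, generated from 3 as in step 2, is not iodinated but coupled in the same flask with benzylic chloride 7 (ZnCl2, Pd(PPh3)4, THF, −72 °C → rt), the known zerovalent-palladium-catalysed coupling of alkenylalanes with benzyl halides. This makes no new compound (F0) and bypasses 5 and 8.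

**Further compounds**

F1 | step 6 | methyl (R,E)-4-[4-(benzyloxy)-3-methoxyphenyl]-4-hydroxybut-2-enoate | COC(=O)/C=C/[C@@H](O)c1ccc(OCc2ccccc2)c(OC)c1
F2 | step 6 | methyl (R,E)-4-[4-(benzyloxy)-3-methoxyphenyl]-4-{[(bromomethyl)dimethylsilyl]oxy}but-2-enoate | COC(=O)/C=C/[C@@H](O[Si](C)(C)CBr)c1ccc(OCc2ccccc2)c(OC)c1
F3 | step 6 | methyl 2-{(4S,5R)-5-[4-(benzyloxy)-3-methoxyphenyl]-2,2-dimethyl-1,2-oxasilolan-4-yl}acetate | COC(=O)C[C@@H]1C[Si](C)(C)O[C@H]1c1ccc(OCc2ccccc2)c(OC)c1
F4 | step 6 | (R)-4-{(R)-[4-(benzyloxy)-3-methoxyphenyl](hydroxy)methyl}oxolan-2-one | O=C1OC[C@H]([C@@H](O)c2ccc(OCc3ccccc3)c(OC)c2)C1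
F5 | step 6 | (R)-4-{(R)-[4-(benzyloxy)-3-methoxyphenyl][(tert-butyldimethylsilyl)oxy]methyl}oxolan-2-one | O=C1OC[C@H]([C@@H](O[Si](C)(C)C(C)(C)C)c2ccc(OCc3ccccc3)c(OC)c2)C1
F6 | step 6 | (3RS,4S)-4-{(R)-[4-(benzyloxy)-3-methoxyphenyl][(tert-butyldimethylsilyl)oxy]methyl}-3-hydroxyoxolan-2-one | O=C1OC[C@H]([C@@H](O[Si](C)(C)C(C)(C)C)c2ccc(OCc3ccccc3)c(OC)c2)C1O
F7 | step 6 | (3S,4R)-3-[4-(benzyloxy)-3-methoxybenzyl]-4-{(R)-[4-(benzyloxy)-3-methoxyphenyl][(tert-butyldimethylsilyl)oxy]methyl}-3-hydroxyoxolan-2-one | COc1cc(C[C@@]2(O)C(=O)OC[C@@H]2[C@@H](O[Si](C)(C)C(C)(C)C)c2ccc(OCc3ccccc3)c(OC)c2)ccc1OCc1ccccc1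
F8 | step 7 | (2S,3R,4R)-2-[4-(benzyloxy)-3-methoxybenzyl]-4-[4-(benzyloxy)-3-methoxyphenyl]-2,4-dihydroxy-3-(hydroxymethyl)butanoic acid | OC(=O)[C@](O)(Cc1ccc(OCc2ccccc2)c(OC)c1)[C@H](CO)[C@@H](O)c1ccc(OCc2ccccc2)c(OC)c1
F0 | step 4 | none | none
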